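Follow one charge of substrate through a closed, stirred flask where it can turn three ways and where target can also leave solution as crystals.

    substrate ⇌ target (K1 = 2.8, k1 = 0.42 /s, Ea1 = 74.0 kJ/mol, ΔH1 = −29.0 kJ/mol)
    substrate ⇌ isomer of the product (K2 = 24, k2 = 0.14 /s, Ea2 = 62.0 kJ/mol, ΔH2 = −69.0 kJ/mol)
    substrate ⇌ third isomer (K3 = 2.2, k3 = 0.27 /s, Ea3 = 74.0 kJ/mol, ΔH3 = −9.00 kJ/mol)
    crystals ⇌ target, rate k4*(cs4 - [target]) while solid is left; crystals form when [target] > cs4 (cs4 = 0.0038 mM, k4 = 41 /s)
    (constants at 0 °C)

all flasks: substrate 0.20 mM; time 20 s
- dusk: temperature 0 °C
- winter: temperature 8 °C

- amounts and yields of target count crystals too
- given per volume of solution although it is solid: crystals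
- all constants are for 0 °C and move with temperature by the activation energies and enthalpies

* which of these there is most of at the end, counted by the substrate in it, dusk (isomer of the product / target / substrate / third isomer)
* which of these there is most of at the end, counted by the substrate in it, winter (isomer of the product / target / substrate / third isomer)
* final amount of the leader among these, as a percentage of the substrate charged, in dusk
* final amount of the leader among these, as a percentage of the substrate charged, in winter

Here is what looks wrong: the isomer of the product has the equilibrium constant 24, larger than the 2.8 of target, yet we expect target to lead at dusk. Once crystals stand, [target] sits near 0.0038 mM, which is 1.90% of the charge. So the way back from target runs at 5.70 × 10⁻⁴ mM/s while crystals stand, far slower than the 0.0840 mM/s forward at the start, but the forward flow shrinks as substrate goes, so we come back to this way back below. The isomer of the product returns with a time constant of 171 s, far longer than 20 s, so its large constant has no time to show. This is kinetic control, and we carry one quantity, the branch share, the part of what leaves substrate on the two lasting routes that becomes target: 75.0%.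

Third isomer is a side tank. At dusk it takes 32.5% of the first departures and returns at 0.123 /s, and 67.5% of each return escapes. The pair of substrate and third isomer therefore drains at 0.0828 /s, and by 20 s we reckon it holds 7.13% of the charge. Our first go gives target 69.7% and the isomer of the product 23.2%.

Now we put that isomer back in. By our reckoning it returns 2.71 × 10⁻⁴ mM/s to substrate, dissolved target returns 5.70 × 10⁻⁴ mM/s, and together they keep a floor of 2.40% of the charge in the pair. Splitting the returned flow by the branch share, target gains a net 0.607% over the run. We commit to 68.5% of target at dusk. For winter we go as far as the sign: 74.0 kJ/mol exceeds 62.0 kJ/mol, so the share rises at 8 °C.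

The forecast names target at dusk with 67% and target in winter with 77%, on the ground that “the target step acts as a nearly one-way sink”. Its dusk figure stands below ours.

The flask gives target as leader at dusk with 67.6%, and target in winter with 78.1%. At dusk the isomer of the product stands at 22.3%, and the pair still holds 1.83% of substrate and 8.28% of third isomer. The branch share of what has left that pair gives 67.4% of target at dusk. On the reading of dusk at 12 s, the pair holds 2.77% of substrate and 14.1% of third isomer, so the share gives 62.3%, and target stood at 62.3%.

The constants are made up; the flask was simulated.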